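Rings are lettered A–E starting at the 3,5-dihydroxyphenoxy terminus and the ether oxygens O1–O4 in the same direction; C1 of each ring sits on its ether oxygen nearer ring A. Ring A (O1 on C1, hydroxyls on C3 and C5) is a phloroglucinol whose six carbons map onto 6-methyl-2-pyranone. Everything rests on disconnecting ring A at C3–C4: a 4-aryloxy-6-methyl-2-pyranone carrying protected ring B on O1 is isomerised by LiN(SiMe3)2, which in one operation closes the carbocycle and turns both lactone oxygens into the ring A hydroxyls. The precursor comes from triacetic acid lactone and a ring B phenol. Rings C, D and E follow by copper-catalysed etherification/Baeyer–Villiger cycles; BBr3 frees all hydroxyls.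

Key step: step 5

Remarks on the chemistry
- Atom provenance: O1 is delivered by the ring B phenol. The 4-oxygen of the lactone is lost when C4 is activated; the lactone carbonyl oxygen becomes the C3 hydroxyl and the lactone ring oxygen the C5 hydroxyl of ring A.
- The lactone is activated as its 4-bromide, because a halide offers the flanked phenoxide no second electrophilic centre (no sulfonyl transfer).
- The ring B phenol is made from 2-hydroxy-4,6-dimethoxybenzaldehyde, so its three oxygens are differentiated from the start and no selective mono-methylation is needed.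
- Assumption: compounds 1, 5, 13 and 17 are taken as purchasable (17 is otherwise one bromination away from 3,5-dimethoxybenzaldehyde).

Step 1
Reactants: 1 2-hydroxy-4,6-dimethoxybenzaldehyde
Product: 2 2-(benzyloxy)-4,6-dimethoxybenzaldehyde
Conditions: BnBr, K2CO3, DMF, 60 °C
Reagents that add atoms: benzyl bromide, BrCc1ccccc1
Why: Williamson ether synthesis; the only acidic site is the phenol, whose phenoxide is alkylated by the reactive benzylic bromide.

Step 2
Reactants: 2 2-(benzyloxy)-4,6-dimethoxybenzaldehyde
Product: 4 2-(benzyloxy)-4,6-dimethoxyphenol, via aryl formate 3 (not isolated)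
Conditions: mCPBA, CH2Cl2, 0 °C to rt; then K2CO3 (cat.), MeOH, rt
Reagents that add atoms: mCPBA (3-chloroperoxybenzoic acid), OOC(=O)c1cccc(Cl)c1
Why: Baeyer–Villiger oxidation, in which the 2,4,6-trialkoxyphenyl group migrates far better than hydrogen, followed by methanolysis of the aryl formate.

Step 3
Reactants: 5 triacetic acid lactone (4-hydroxy-6-methyl-2H-pyran-2-one)
Product: 6 4-bromo-6-methyl-2H-pyran-2-one
Conditions: Bu4NBr, P2O5, toluene, 100 °C
Reagents that add atoms: tetrabutylammonium bromide, CCCC[N+](CCCC)(CCCC)CCCC.[Br-]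
Why: Deoxybromination of a vinylogous acid: the 4-hydroxyl is phosphorylated and replaced by bromide through addition–elimination at C4.

Step 4
Reactants: 4 2-(benzyloxy)-4,6-dimethoxyphenol; 6 4-bromo-6-methyl-2H-pyran-2-one
Product: 7 4-[2-(benzyloxy)-4,6-dimethoxyphenoxy]-6-methyl-2H-pyran-2-one
Conditions: K2CO3, DMF, rt to 50 °C, argon
Reagents that add atoms: none
Why: Nucleophilic vinylic substitution (addition–elimination) at C4, the β-carbon of the unsaturated lactone, which is trigonal and open even to the flanked phenoxide; this creates O1.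

Step 5
Reactants: 7 4-[2-(benzyloxy)-4,6-dimethoxyphenoxy]-6-methyl-2H-pyran-2-one
Product: 10 5-[2-(benzyloxy)-4,6-dimethoxyphenoxy]benzene-1,3-diol, via lithium dienolate 8 (not isolated), via open-chain ketene enolate 9 (not isolated)
Conditions: LiN(SiMe3)2 (3.3 equiv), THF, slow addition of 7 at −78 °C (0.02 M), then −78 °C to rt; 1 M HCl
Reagents that add atoms: none
Why: Proposed new method: LiN(SiMe3)2 removes a proton from the C6 methyl group, the most acidic C–H because it is vinylogous to the lactone carbonyl, and on warming dienolate 8 should expel the ring oxygen from its ester-enolate end (E1cB-type opening, as aryl ester enolates give ketenes) to form ketene enolate 9, in which the methyl-ketone enolate and the ketene stay cis on the former C4=C5 double bond. The enolate carbon (former methyl) then adds to the ketene carbon (former lactone carbonyl), a six-membered carbocyclic closure by intramolecular C-acylation, equally describable as a 6π electrocyclisation of the dienyl ketene, which forms ring A C3–C4; proton transfer and further base give the aromatic resorcinol dianion. The nearest precedents are base-mediated Claisen ring closures of triacetic acid esters to phloroglucinol, the alkali-promoted rearrangement of 2,6-dimethyl-4-pyranone into orcinol and the fragmentation of aryl ester enolates to ketenes. No stereocentre is created. The step needs C-acylation to win over re-lactonisation through oxygen, intermolecular condensation and loss of the aryloxy group: O-acylation only regenerates 8 whereas aromatisation is irreversible, slow addition of 7 to excess base at high dilution keeps neutral pyranone away from the anion, and the bulky amide and its weakly nucleophilic amine neither add to C4 nor trap the ketene.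

Step 6
Reactants: 10 5-[2-(benzyloxy)-4,6-dimethoxyphenoxy]benzene-1,3-diol
Product: 11 1-(benzyloxy)-2-(3,5-dimethoxyphenoxy)-3,5-dimethoxybenzene
Conditions: Me2SO4, K2CO3, acetone, reflux
Reagents that add atoms: dimethyl sulfate, COS(=O)(=O)OC
Why: Williamson O-methylation; the hard electrophile with K2CO3 in acetone favours O- over C-methylation of the phloroglucinol-type ring A.

Step 7
Reactants: 11 1-(benzyloxy)-2-(3,5-dimethoxyphenoxy)-3,5-dimethoxybenzene
Product: 12 2-(3,5-dimethoxyphenoxy)-3,5-dimethoxyphenol (A–B phenol)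
Conditions: H2 (1 atm), Pd/C, EtOAc/MeOH, rt
Reagents that add atoms: none
Why: Hydrogenolysis of the benzyl ether on Pd/C, to which methyl and diaryl ethers are inert, unveils the ring B C6 hydroxyl.

Step 8
Reactants: 12 2-(3,5-dimethoxyphenoxy)-3,5-dimethoxyphenol; 13 4-bromo-3,5-dimethoxybenzaldehyde
Product: 14 4-[2-(3,5-dimethoxyphenoxy)-3,5-dimethoxyphenoxy]-3,5-dimethoxybenzaldehyde (A–B–C aldehyde)
Conditions: CuI (10 mol %), picolinic acid (20 mol %), K3PO4, DMSO, 90 °C, argon
Reagents that add atoms: none
Why: Ullmann-type copper-catalysed C–O coupling; the para formyl group makes the C–Br bond electron-poor and the picolinate ligand is suited to ortho-substituted partners, so the phenoxide of 12 should replace bromide at the carbon flanked by two methoxy groups, creating O2.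

Step 9
Reactants: 14 A–B–C aldehyde
Product: 16 4-[2-(3,5-dimethoxyphenoxy)-3,5-dimethoxyphenoxy]-3,5-dimethoxyphenol (A–B–C phenol), via aryl formate 15 (not isolated)
Conditions: mCPBA, CH2Cl2, 0 °C to rt; then K2CO3 (cat.), MeOH, rt
Reagents that add atoms: mCPBA (3-chloroperoxybenzoic acid), OOC(=O)c1cccc(Cl)c1
Why: Baeyer–Villiger oxidation, in which the aryl group with a para aryloxy donor migrates in preference to hydrogen (as 3,4,5-trialkoxybenzaldehydes do), then formate methanolysis frees the ring C C4 hydroxyl.

Step 10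
Reactants: 16 A–B–C phenol; 17 2-bromo-3,5-dimethoxybenzaldehyde
Product: 18 2-{4-[2-(3,5-dimethoxyphenoxy)-3,5-dimethoxyphenoxy]-3,5-dimethoxyphenoxy}-3,5-dimethoxybenzaldehyde (A–B–C–D aldehyde)
Conditions: CuI (10 mol %), picolinic acid (20 mol %), K3PO4, DMSO, 90 °C, argon
Reagents that add atoms: none
Why: Ullmann-type copper-catalysed C–O coupling of an unhindered phenol with an aryl bromide activated by its ortho formyl group, creating O3 at ring D C1.

Step 11
Reactants: 18 A–B–C–D aldehyde
Product: 20 2-{4-[2-(3,5-dimethoxyphenoxy)-3,5-dimethoxyphenoxy]-3,5-dimethoxyphenoxy}-3,5-dimethoxyphenol (A–B–C–D phenol), via aryl formate 19 (not isolated)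
Conditions: mCPBA, CH2Cl2, 0 °C to rt; then K2CO3 (cat.), MeOH, rt
Reagents that add atoms: mCPBA (3-chloroperoxybenzoic acid), OOC(=O)c1cccc(Cl)c1
Why: Baeyer–Villiger oxidation, with the ortho aryloxy group promoting aryl migration as in 2-alkoxybenzaldehydes, then formate methanolysis frees the ring D C6 hydroxyl.

Step 12
Reactants: 20 A–B–C–D phenol; 13 4-bromo-3,5-dimethoxybenzaldehyde
Product: 21 4-(2-{4-[2-(3,5-dimethoxyphenoxy)-3,5-dimethoxyphenoxy]-3,5-dimethoxyphenoxy}-3,5-dimethoxyphenoxy)-3,5-dimethoxybenzaldehyde (A–B–C–D–E aldehyde)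
Conditions: CuI (10 mol %), picolinic acid (20 mol %), K3PO4, DMSO, 90 °C, argon
Reagents that add atoms: none
Why: Ullmann-type copper-catalysed C–O coupling of the same kind as step 8, creating O4 at ring E C1.

Step 13
Reactants: 21 A–B–C–D–E aldehyde
Product: 23 4-(2-{4-[2-(3,5-dimethoxyphenoxy)-3,5-dimethoxyphenoxy]-3,5-dimethoxyphenoxy}-3,5-dimethoxyphenoxy)-3,5-dimethoxyphenol (decamethyl ether of the target), via aryl formate 22 (not isolated)
Conditions: mCPBA, CH2Cl2, 0 °C to rt; then K2CO3 (cat.), MeOH, rt
Reagents that add atoms: mCPBA (3-chloroperoxybenzoic acid), OOC(=O)c1cccc(Cl)c1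
Why: Baeyer–Villiger oxidation as in step 9, then formate methanolysis frees the ring E C4 hydroxyl.

Step 14
Reactants: 23 decamethyl ether of the target
Product: 24 CNP0018313.0 (target)
Conditions: BBr3 (excess), CH2Cl2, −78 °C to rt; then MeOH, H2O, argon
Reagents that add atoms: none
Why: Lewis-acid ether cleavage; BBr3 binds each methoxy oxygen and bromide attacks the methyl carbon (SN2), whereas the diaryl ether bonds offer no sp3 carbon and should stay intact.

Compound list
1 | 2-hydroxy-4,6-dimethoxybenzaldehyde | COc1cc(O)c(C=O)c(OC)c1 | starting material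
2 | 2-(benzyloxy)-4,6-dimethoxybenzaldehyde | COc1cc(OCc2ccccc2)c(C=O)c(OC)c1 | intermediate
3 | 2-(benzyloxy)-4,6-dimethoxyphenyl formate | COc1cc(OCc2ccccc2)c(OC=O)c(OC)c1 | intermediate (not isolated)
4 | 2-(benzyloxy)-4,6-dimethoxyphenol (ring B phenol) | COc1cc(OCc2ccccc2)c(O)c(OC)c1 | intermediate
5 | triacetic acid lactone (4-hydroxy-6-methyl-2H-pyran-2-one) | CC1=CC(O)=CC(=O)O1 | starting material
6 | 4-bromo-6-methyl-2H-pyran-2-one | CC1=CC(Br)=CC(=O)O1 | intermediate
7 | 4-[2-(benzyloxy)-4,6-dimethoxyphenoxy]-6-methyl-2H-pyran-2-one | CC1=CC(Oc2c(OC)cc(OC)cc2OCc2ccccc2)=CC(=O)O1 | intermediate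
8 | lithium 4-[2-(benzyloxy)-4,6-dimethoxyphenoxy]-6-methylidene-6H-pyran-2-olate (dienolate) | [Li+].C=C1C=C(Oc2c(OC)cc(OC)cc2OCc2ccccc2)C=C([O-])O1 | intermediate (not isolated)
9 | lithium (3E)-4-[2-(benzyloxy)-4,6-dimethoxyphenoxy]-6-oxohexa-1,3,5-trien-2-olate (ketene enolate, enolate carbon and ketene cis) | [Li+].[O-]C(=C)/C=C(\C=C=O)Oc1c(OC)cc(OC)cc1OCc1ccccc1 | intermediate (not isolated)
10 | 5-[2-(benzyloxy)-4,6-dimethoxyphenoxy]benzene-1,3-diol (A–B diol) | Oc1cc(O)cc(Oc2c(OC)cc(OC)cc2OCc2ccccc2)c1 | intermediate
11 | 1-(benzyloxy)-2-(3,5-dimethoxyphenoxy)-3,5-dimethoxybenzene | COc1cc(OC)cc(Oc2c(OC)cc(OC)cc2OCc2ccccc2)c1 | intermediate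
12 | 2-(3,5-dimethoxyphenoxy)-3,5-dimethoxyphenol (A–B phenol) | COc1cc(OC)cc(Oc2c(OC)cc(OC)cc2O)c1 | intermediate
13 | 4-bromo-3,5-dimethoxybenzaldehyde | COc1cc(C=O)cc(OC)c1Br | starting material
14 | 4-[2-(3,5-dimethoxyphenoxy)-3,5-dimethoxyphenoxy]-3,5-dimethoxybenzaldehyde (A–B–C aldehyde) | COc1cc(OC)cc(Oc2c(OC)cc(OC)cc2Oc2c(OC)cc(C=O)cc2OC)c1 | intermediate
15 | 4-[2-(3,5-dimethoxyphenoxy)-3,5-dimethoxyphenoxy]-3,5-dimethoxyphenyl formate | COc1cc(OC)cc(Oc2c(OC)cc(OC)cc2Oc2c(OC)cc(OC=O)cc2OC)c1 | intermediate (not isolated)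
16 | 4-[2-(3,5-dimethoxyphenoxy)-3,5-dimethoxyphenoxy]-3,5-dimethoxyphenol (A–B–C phenol) | COc1cc(OC)cc(Oc2c(OC)cc(OC)cc2Oc2c(OC)cc(O)cc2OC)c1 | intermediate
17 | 2-bromo-3,5-dimethoxybenzaldehyde | COc1cc(C=O)c(Br)c(OC)c1 | starting material
18 | 2-{4-[2-(3,5-dimethoxyphenoxy)-3,5-dimethoxyphenoxy]-3,5-dimethoxyphenoxy}-3,5-dimethoxybenzaldehyde (A–B–C–D aldehyde) | COc1cc(OC)cc(Oc2c(OC)cc(OC)cc2Oc2c(OC)cc(Oc3c(OC)cc(OC)cc3C=O)cc2OC)c1 | intermediate
19 | formate ester of 20 (aryl formate on ring D C6) | COc1cc(OC)cc(Oc2c(OC)cc(OC)cc2Oc2c(OC)cc(Oc3c(OC)cc(OC)cc3OC=O)cc2OC)c1 | intermediate (not isolated)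
20 | 2-{4-[2-(3,5-dimethoxyphenoxy)-3,5-dimethoxyphenoxy]-3,5-dimethoxyphenoxy}-3,5-dimethoxyphenol (A–B–C–D phenol) | COc1cc(OC)cc(Oc2c(OC)cc(OC)cc2Oc2c(OC)cc(Oc3c(OC)cc(OC)cc3O)cc2OC)c1 | intermediate
21 | 4-(2-{4-[2-(3,5-dimethoxyphenoxy)-3,5-dimethoxyphenoxy]-3,5-dimethoxyphenoxy}-3,5-dimethoxyphenoxy)-3,5-dimethoxybenzaldehyde (A–B–C–D–E aldehyde) | COc1cc(OC)cc(Oc2c(OC)cc(OC)cc2Oc2c(OC)cc(Oc3c(OC)cc(OC)cc3Oc3c(OC)cc(C=O)cc3OC)cc2OC)c1 | intermediate
22 | formate ester of 23 (aryl formate on ring E C4) | COc1cc(OC)cc(Oc2c(OC)cc(OC)cc2Oc2c(OC)cc(Oc3c(OC)cc(OC)cc3Oc3c(OC)cc(OC=O)cc3OC)cc2OC)c1 | intermediate (not isolated)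
23 | 4-(2-{4-[2-(3,5-dimethoxyphenoxy)-3,5-dimethoxyphenoxy]-3,5-dimethoxyphenoxy}-3,5-dimethoxyphenoxy)-3,5-dimethoxyphenol (decamethyl ether, free hydroxyl on ring E C4) | COc1cc(OC)cc(Oc2c(OC)cc(OC)cc2Oc2c(OC)cc(Oc3c(OC)cc(OC)cc3Oc3c(OC)cc(O)cc3OC)cc2OC)c1 | intermediate
24 | CNP0018313.0, the pentameric phloroglucinol ether A–O1–B–O2–C–O3–D–O4–E with eleven free hydroxyls (no stereocentre) | Oc1cc(O)cc(Oc2c(O)cc(O)cc2Oc2c(O)cc(Oc3c(O)cc(O)cc3Oc3c(O)cc(O)cc3O)cc2O)c1 | target

Total step count: 14. Longest linear sequence: 13 steps (steps 1, 2 and 4 to 14; step 3 is a one-step side branch).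

Steps most likely to fail

Step 5. The dienolate may not open to the ketene below the temperature at which it condenses with a second pyranone, or the open form may simply re-close through oxygen, so that starting lactone or oligomers are recovered; addition–elimination at C4 with loss of the aryloxide is the other escape. The fallback sets out from phenol 4 and uses known chemistry: Ullmann-type coupling of 4 with 1-bromo-3,5-dimethoxybenzene (COc1cc(Br)cc(OC)c1) under CuI, picolinic acid, K3PO4 in DMSO at 90 °C, the favourable pairing of a flanked phenol with an unhindered aryl bromide. It forms O1 at ring A C1 and delivers benzyl ether 11 directly, so the route is rejoined at compound 11. This fallback makes no compound outside the list (F0).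

Step 8. Oxidative addition and phenoxide transfer at the bromide flanked by two methoxy groups may be slow, so that protodebromination of 13 and oxidative degradation of the electron-rich phenol 12 take over. The fallback sets out from 12 and replaces copper catalysis by an uncatalysed SNAr reaction with 4-fluoro-3,5-dimethoxybenzaldehyde (COc1cc(C=O)cc(OC)c1F), Cs2CO3, DMSO, 120 °C. Attack on the fluoride-bearing carbon goes through a Meisenheimer adduct stabilised by the para formyl group and is much less sensitive to the flanking substituents. It gives aldehyde 14, where the route is rejoined; the same switch is open at step 12 (from 20 to 21). This fallback makes no compound outside the list (F0).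

Step 14. Cleavage of ten methyl ethers may stop at partially methylated mixtures, and the free polyphenol may oxidise in air during chromatography. The fallback sets out from 23: after the BBr3 treatment the crude product is not isolated but peracetylated (Ac2O, pyridine, DMAP, rt) to the undecaacetate of the target F1, which is stable, can be purified on silica and separated from under-demethylated material. Acid methanolysis (HCl generated from AcCl in degassed MeOH, rt, argon) then releases 24 with only volatile by-products, where the route ends.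

Further compounds
F0 | step 5 | none | none
F0 | step 8 | none | none
F1 | step 14 | undecaacetate of 24 (all eleven hydroxyls as acetates) | CC(=O)Oc1cc(OC(C)=O)cc(Oc2c(OC(C)=O)cc(OC(C)=O)cc2Oc2c(OC(C)=O)cc(Oc3c(OC(C)=O)cc(OC(C)=O)cc3Oc3c(OC(C)=O)cc(OC(C)=O)cc3OC(C)=O)cc2OC(C)=O)c1
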